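Atom labels used throughout: dihydrobenzofuran numbering (O1, C2, C3, C3a, C4–C7, C7a). C9 is the CH2 on C3. Ring A is the benzo ring, ring B the dihydrofuran, ring C the aryl group on C2 (primed atoms) and ring D the benzoate ring.

## Analysis of the target

Compound 29 is an 8–5′ neolignan built on a 2-aryl-2,3-dihydrobenzofuran. Ring A (C3a–C7a) is fused to ring B (O1, C2, C3), C2 carries the 4-hydroxy-3-methoxyphenyl ring C, and the oxygen on C9 is acylated by 4-hydroxybenzoic acid (ring D), while C7 bears a methoxy group and C5 a (Z)-3-oxoprop-1-enyl chain. The only stereocentres, C2 (S) and C3 (R), are adjacent and place ring C and C9 trans on ring B. Trans is the more stable arrangement, so the relative configuration can be left to substrate control once one centre is fixed in absolute terms. The third stereochemical element is the Z double bond of the enal, which is the less stable geometry, and the donor O1 para to the chain lowers the rotation barrier as soon as the carbonyl is protonated or a nucleophile adds. Other sensitive points are the C9 benzoate, which no hydride reagent will spare, the two free phenols, and the O1–C2 bond, which the free para hydroxyl of ring C can reopen under base or oxidant. The main difficulty is therefore the order of events: absolute configuration early, all reductions before the ester, and the enal exposed to as few reagents as possible. The strategy rests on the ring C hydroxyl standing para to C2, because oxidising that 4-alkylguaiacol makes C2 the exocyclic carbon of a para-quinone methide, and the ring A phenol oxygen O1 is placed to close the five-membered ring B onto it. At that stage the C5 substituent, para to O1, is carried as a methyl ester, so ring A is the electron-poor phenol and only ring C is oxidised.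

## Retrosynthetic reasoning

**29 to 28.** Only the two O–Si bonds on rings C and D are cut last. Aryl silyl ethers fall under buffered, nearly neutral conditions, the only kind of deprotection a Z-enal conjugated to a para oxygen can be expected to tolerate.

**28 to 23 and 26.** The acyl–O bond at C9 is cut. The ester cannot survive any hydride step, so it enters after the last reduction. The forward reaction must acylate a primary alcohol beside a Z-enal without strongly nucleophilic catalysts. Acid 26 comes from 24 by silylation.

**23 to 22, 21 and 20.** The enal is traced to the Z-allylic alcohol of diol 22. The two primary alcohols are told apart by an oxidant that touches only allylic alcohols, which saves a protect/deprotect pair. Diol 22 comes from hydroxy ester 21 by reduction, and 21 from 20 by selective release of the C9 silyl ether. This acid step is placed at the enoate stage because the electron-rich cinnamyl alcohol of 22 would ionise under acid.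

**20 to 18 and 19.** The side-chain C=C bond is cut. A Z-selective phosphonate olefination of an aromatic aldehyde is the most dependable source of a Z-cinnamoyl unit. An ylide carrying a masked aldehyde would save two redox steps, but it controls geometry less well. Its unmasking also needs acid, which would ionise a vinylogous para-alkoxybenzyl acetal and lose the geometry. The two extra redox steps are accepted.

**18 to 17, 16 and 15.** These steps adjust the oxidation level at C5 and cap the ring C phenol. Capping comes directly after ring closure, because the free para hydroxyl is what allows O1–C2 to reopen. A bulkier silyl group than the one at C9 is chosen so that the two can be separated later.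

**15 to 14 and 13 (key disconnection).** O1–C2 is cut. The bond is benzylic to ring C and para to its hydroxyl, so it maps onto addition of the ring A phenol to para-quinone methide 14, which comes from 13 by loss of two hydrogens. The gain is that 13 has a single stereocentre and no heterocycle. The forward step must oxidise only ring C, close ring B faster than 14 tautomerises, and place ring C trans to C9.

**13 to 12, 11 and 10.** Both phenols are held as benzyl ethers so that one neutral hydrogenolysis frees them together. C9 is traced to a carboxylic acid that can be reduced selectively beside the ring A ester.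

**10 to 9, then 7 and 8.** The C3 stereocentre is traced to enantioselective hydrogenation of the C2=C3 alkene of 9, in which the carboxyl group (the future C9) serves as the binding handle for the catalyst. Cutting C2=C3 by a Perkin condensation gives arylacetic acid 7 and the commercial aldehyde 8.

**7 to 6, 5, 4 and 3, then 1 and 2.** The C3a–C3 bond is cut by an aromatic Claisen rearrangement. Compound 1 has only one free ortho position, so regiochemistry is not in question. The price is the terminal allyl carbon, which is removed by oxidative cleavage.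

## Alternatives that were turned down

**Alternative 1:**
- **Disconnection.** Two C–C bonds, C2–C1′ and C3–C9, are cut at once. This leads back to the aromatic 5-(dimethoxymethyl)-7-methoxybenzofuran A1, the ring C pinacol boronate A2 and an allyl electrophile.
- **Forward key step.** A1 would be metalated at C2 and combined with A2 to give a tetracoordinate boronate. Its C3 would attack a chiral π-allyl complex of palladium while ring C shifts from boron to C2. This should give the 3-allyl-2-aryl-2-boryl-2,3-dihydrobenzofuran A3 with aryl and allyl trans.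
- **For it.** Three fragments, two skeletal bonds and both stereocentres come together in one catalytic operation. The C5 acetal is one mild hydrolysis from the aldehyde, whereas the chosen route spends two redox steps on its ester. On both points this alternative is stronger.
- **Against it.** A3 is still far from 29.
  - Boron on the fully substituted C2 must be exchanged for hydrogen with retention. That carbon is benzylic, oxygen-bearing and para to a silyloxy group, so any carbanionic or radical character flattens it.
  - The allyl group has two carbons too many. It must be isomerised, cleaved and reduced through a C3 aldehyde, from which O1 can be expelled by β-elimination.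
  - Migration-coupled dearomatisation is much better established for indole-type nucleophiles than for an electron-rich benzofuran, so the enantioselectivity is an open question.
- **Comparison.** After these repairs most of the step advantage is lost. The chosen strategy makes only one bond and one stereocentre in its key step. In return, every skeletal atom brought in after the allyl cleavage stays in 29, the absolute configuration comes from a separate step that can be checked, and the trans outcome is backed by thermodynamics.

**Alternative 2:**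
- **Disconnection.** The C3–C3a bond is cut, and ring B is traced to the six-membered heterocycle of the (S)-flavanone A4.
- **Forward key step.** A hypervalent iodine oxidant with acid in an orthoformate solvent would form the enol ether of A4 and attack it at C3. Ring A would then shift from the former carbonyl carbon to C3, contracting the ring to the trans methyl ester A5.
- **For it.** C9 arrives with the right carbon count, C2 is carried over from A4, and trans is favoured both by anti migration and by the epimerisable C3. The C5 bromide would allow alkyne cross-coupling and semi-hydrogenation. That fixes the Z geometry more safely and in fewer steps than the aldehyde, olefination and reduction sequence of the chosen route, which is a real advantage.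
- **Against it.**
  - Three processes start from the same C3-iodinated intermediate: the shift of ring A, the shift of ring C from C2 to C3, and plain dehydrogenation of the heterocycle. The richer arene migrates. Ring C keeps a methoxy donor even as its pivalate, while ring A is brominated, so the wanted shift is the electronically weaker one.
  - The stereocentre of A4 racemises by reversible retro-oxa-Michael ring opening under the same acidic, enolising conditions. Obtaining A4 enantioenriched is an asymmetric problem of its own.
  - In A5 the C3 hydrogen is α to an ester and β to the aryloxide O1, so base can open ring B by an E1cB path and erase both centres.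
- **Comparison.** The chosen route keeps C9 at the alcohol level from before ring closure, so that path does not exist. Its chemoselectivity in the key step rests on a large electronic difference between two phenols, not on a narrow contest between two migrating groups.

**Alternative 3:**
- **Disconnection.** C2–C3 and O1–C2 are cut in a [4+1] sense. This gives the nitrovinylphenol A6 as the four-atom unit and the chiral ring C benzyl sulfonium salt A7 (drawn with a C2-symmetric thiolane as a representative sulfide) as the one-carbon unit.
- **Forward key step.** The ylide from A7 (the enantiomer that gives the required C3 configuration) would add to the β-carbon of A6, and the phenoxide would then displace the sulfide at C2, closing ring B to the trans 3-(nitromethyl) compound A8.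
- **For it.** The step is convergent and forms two bonds and both stereocentres. The nitromethyl carbon has the right count for C9, and the bromide handle carries the same side-chain advantage as in Alternative 2. In bonds formed per step it is stronger than the chosen strategy.
- **Against it.**
  - The annulation is established for carbonyl-stabilised ylides. A benzylic ylide is far more basic than the phenoxide of A6, so proton transfer competes with addition.
  - A para-silyloxybenzyl sulfonium ion ionises easily, which opens a racemic background path.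
  - The chiral sulfide is stoichiometric, and its stereocentres are remote from C3, where the absolute configuration is decided.
  - Converting CH2NO2 into CH2OH needs a Nef reaction and a reduction. These conditions are harsh on an aryl silyl ether and pass through a C3 aldehyde that can epimerise or expel O1.
- **Comparison.** The chosen strategy is longer and linear. In return, the absolute configuration is set in a catalytic step with a directing carboxylate next to the new centre, and ring closure follows the pathway by which this skeleton forms from quinone methides in general.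

Key step: step 11

Assumption: the hydrogenation catalyst of step 7 is used as the ligand antipode that delivers (R)-10. The sense of induction must be assigned on the first run, and both antipodes of the ligand are accessible.

## Steps

Step 1
Reactants: 1 methyl vanillate; 2 allyl bromide
Product: 3 methyl 4-(allyloxy)-3-methoxybenzoate
Conditions: K2CO3, acetone, reflux
Reagents that add atoms: none
Why: Williamson etherification of the phenoxide with a reactive allylic halide; the ester is inert to carbonate in acetone.

Step 2
Reactants: 3 methyl 4-(allyloxy)-3-methoxybenzoate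
Product: 4 methyl 3-allyl-4-hydroxy-5-methoxybenzoate
Conditions: N,N-diethylaniline, 200 °C
Reagents that add atoms: none
Why: Aromatic Claisen rearrangement, a concerted [3,3] shift followed by tautomerisation. One ortho position is blocked by the methoxy group, so the allyl group can only reach the free ortho carbon, which forms the future C3a–C3 bond.

Step 3
Reactants: 4 methyl 3-allyl-4-hydroxy-5-methoxybenzoate
Product: 5 methyl 3-allyl-4-(benzyloxy)-5-methoxybenzoate
Conditions: BnBr, K2CO3, DMF, 60 °C
Reagents that add atoms: benzyl bromide, BrCc1ccccc1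
Why: Williamson benzylation. The benzyl ether masks the future O1 through cleavage, condensation and reduction, and is later removed together with that of ring C.

Step 4
Reactants: 5 methyl 3-allyl-4-(benzyloxy)-5-methoxybenzoate
Product: 6 methyl 4-(benzyloxy)-3-methoxy-5-(2-oxoethyl)benzoate
Conditions: K2OsO4·2H2O (2 mol%), NaIO4, 2,6-lutidine, dioxane/H2O, rt
Reagents that add atoms: sodium periodate, [Na+].[O-]I(=O)(=O)=O
Why: Lemieux–Johnson cleavage, that is catalytic dihydroxylation and periodate scission of the terminal alkene, with 2,6-lutidine suppressing over-oxidation. Benzyl ether, ester and arene are left alone, which a one-step RuO4 cleavage would not guarantee.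

Step 5
Reactants: 6 methyl 4-(benzyloxy)-3-methoxy-5-(2-oxoethyl)benzoate
Product: 7 2-[2-(benzyloxy)-3-methoxy-5-(methoxycarbonyl)phenyl]acetic acid
Conditions: NaClO2, NaH2PO4, 2-methylbut-2-ene, t-BuOH/H2O, 0 °C to rt
Reagents that add atoms: sodium chlorite, [Na+].[O-]Cl=O
Why: Pinnick oxidation, selective for aldehydes under buffered conditions. The alkene scavenger removes hypochlorous acid before it can chlorinate the arene, and the sensitive arylacetaldehyde is used without storage.

Step 6
Reactants: 7 2-[2-(benzyloxy)-3-methoxy-5-(methoxycarbonyl)phenyl]acetic acid; 8 4-(benzyloxy)-3-methoxybenzaldehyde (O-benzylvanillin)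
Product: 9 (E)-3-[4-(benzyloxy)-3-methoxyphenyl]-2-[2-(benzyloxy)-3-methoxy-5-(methoxycarbonyl)phenyl]prop-2-enoic acid
Conditions: Ac2O, Et3N, 110 °C; then H2O
Reagents that add atoms: none
Why: Perkin condensation in its arylacetic acid variant: the anhydride activates the acid, the amine enolises it, and aldol addition and elimination follow. It forms the C2=C3 bond and is known to favour the E acid with the two aryl groups cis, which can be purified by crystallisation.

Step 7
Reactants: 9 (E)-3-[4-(benzyloxy)-3-methoxyphenyl]-2-[2-(benzyloxy)-3-methoxy-5-(methoxycarbonyl)phenyl]prop-2-enoic acid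
Product: 10 (R)-3-[4-(benzyloxy)-3-methoxyphenyl]-2-[2-(benzyloxy)-3-methoxy-5-(methoxycarbonyl)phenyl]propanoic acid
Conditions: [Ir(cod)(L*)][B(3,5-(CF3)2C6H3)4] (1 mol%, L* = spirobiindane phosphine–oxazoline SIPHOX), H2 (6 atm), Et3N (0.5 equiv), MeOH, rt
Reagents that add atoms: none
Why: Carboxylate-directed iridium-catalysed asymmetric hydrogenation, a known reaction of (E)-α-arylcinnamic acids. The bound carboxylate fixes the alkene on the chiral catalyst and the ligand decides the face, which sets the future C3 as R. The homogeneous catalyst does not touch benzyl ethers or the aromatic ester.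

Step 8
Reactants: 10 (R)-3-[4-(benzyloxy)-3-methoxyphenyl]-2-[2-(benzyloxy)-3-methoxy-5-(methoxycarbonyl)phenyl]propanoic acid
Product: 11 methyl (R)-4-(benzyloxy)-3-{1-[4-(benzyloxy)-3-methoxyphenyl]-3-hydroxypropan-2-yl}-5-methoxybenzoate
Conditions: BH3·THF, THF, 0 °C to rt
Reagents that add atoms: none
Why: Borane reduces a free carboxylic acid through its acyloxyborane much faster than an aromatic ester, so only the future C9 is reduced. No base is present, so the α-aryl stereocentre is not at risk.

Step 9
Reactants: 11 methyl (R)-4-(benzyloxy)-3-{1-[4-(benzyloxy)-3-methoxyphenyl]-3-hydroxypropan-2-yl}-5-methoxybenzoate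
Product: 12 methyl (R)-4-(benzyloxy)-3-{1-[4-(benzyloxy)-3-methoxyphenyl]-3-(tert-butyldimethylsilyloxy)propan-2-yl}-5-methoxybenzoate
Conditions: TBSCl, imidazole, CH2Cl2, rt
Reagents that add atoms: tert-butyldimethylsilyl chloride, CC(C)(C)[Si](C)(C)Cl
Why: Standard silylation of a primary alcohol. The TBS group keeps the C9 hydroxyl from adding to quinone methides of other molecules, makes the substrate soluble in apolar solvent and adds bulk that favours the trans closure.

Step 10
Reactants: 12 methyl (R)-4-(benzyloxy)-3-{1-[4-(benzyloxy)-3-methoxyphenyl]-3-(tert-butyldimethylsilyloxy)propan-2-yl}-5-methoxybenzoate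
Product: 13 methyl (R)-3-[1-(tert-butyldimethylsilyloxy)-3-(4-hydroxy-3-methoxyphenyl)propan-2-yl]-4-hydroxy-5-methoxybenzoate
Conditions: H2 (1 atm), 10% Pd/C, EtOAc, rt
Reagents that add atoms: none
Why: Hydrogenolysis of both aryl benzyl ethers under neutral conditions. Silyl ether, ester and stereocentre are unaffected in ethyl acetate.

Step 11
Reactants: 13 methyl (R)-3-[1-(tert-butyldimethylsilyloxy)-3-(4-hydroxy-3-methoxyphenyl)propan-2-yl]-4-hydroxy-5-methoxybenzoate
Product: 15 methyl (2S,3R)-3-(tert-butyldimethylsilyloxymethyl)-2-(4-hydroxy-3-methoxyphenyl)-7-methoxy-2,3-dihydrobenzofuran-5-carboxylate (trans), via para-quinone methide 14 (not isolated)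
Conditions: Ag2O (1.1 equiv), 4 Å MS, CH2Cl2 (0.01 M), rt, dark
Reagents that add atoms: none
Why: Ag2O removes two electrons and two protons from the electron-rich ring C guaiacol (phenoxyl radical, then loss of a C2 hydrogen) and gives para-quinone methide 14, whose exocyclic carbon is C2. The ring A phenol then adds to C2 in a 1,6-conjugate addition that rearomatises ring C and forms O1–C2, closing ring B in the 5-exo-trig mode. The closest known reaction type is the Ag2O or DDQ dehydrogenation of 4-alkylguaiacols to para-quinone methides with intramolecular capture by a phenol, the same capture that ends every biomimetic 8–5′ coupling. The new stereocentre C2 is controlled by C3: in the envelope-like transition state the quinone methide ring turns away from the CH2OTBS group, and because the addition is reversible through the ring C phenoxide, the more stable trans isomer (2S,3R) is also the thermodynamic product. Site selectivity between the two phenols is secured by the C5 ester para to O1, which raises the oxidation potential of ring A and so blocks both its radical coupling and an ortho-quinone methide at C3–H that would erase the stereocentre. Ring closure must also be faster than tautomerisation of 14 to the C2=C3 stilbene, which intramolecularity, an aprotic solvent and the absence of soluble base all favour. High dilution suppresses coupling at the free C5′ position of ring C, and about one equivalent of oxidant keeps 15 from further dehydrogenation of ring B.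

Step 12
Reactants: 15 methyl (2S,3R)-3-(tert-butyldimethylsilyloxymethyl)-2-(4-hydroxy-3-methoxyphenyl)-7-methoxy-2,3-dihydrobenzofuran-5-carboxylate
Product: 16 methyl (2S,3R)-3-(tert-butyldimethylsilyloxymethyl)-7-methoxy-2-(3-methoxy-4-triisopropylsilyloxyphenyl)-2,3-dihydrobenzofuran-5-carboxylate
Conditions: TIPSCl, imidazole, DMF, rt
Reagents that add atoms: triisopropylsilyl chloride, CC(C)[Si](Cl)(C(C)C)C(C)C
Why: Silylation of the guaiacol hydroxyl. Capping the para hydroxyl at once shuts off the retro-1,6-addition that could reopen O1–C2, and an aryl TIPS ether is chosen because it outlasts the alkyl TBS ether under acid (step 16).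

Step 13
Reactants: 16 methyl (2S,3R)-3-(tert-butyldimethylsilyloxymethyl)-7-methoxy-2-(3-methoxy-4-triisopropylsilyloxyphenyl)-2,3-dihydrobenzofuran-5-carboxylate
Product: 17 [(2S,3R)-3-(tert-butyldimethylsilyloxymethyl)-7-methoxy-2-(3-methoxy-4-triisopropylsilyloxyphenyl)-2,3-dihydrobenzofuran-5-yl]methanol
Conditions: i-Bu2AlH (2.5 equiv), CH2Cl2, −78 °C; aq. potassium sodium tartrate
Reagents that add atoms: none
Why: Hydride reduction of the aromatic ester to the benzylic alcohol. Silyl ethers and the benzylic ether C2–O1 are stable at low temperature.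

Step 14
Reactants: 17 [(2S,3R)-3-(tert-butyldimethylsilyloxymethyl)-7-methoxy-2-(3-methoxy-4-triisopropylsilyloxyphenyl)-2,3-dihydrobenzofuran-5-yl]methanol
Product: 18 (2S,3R)-3-(tert-butyldimethylsilyloxymethyl)-7-methoxy-2-(3-methoxy-4-triisopropylsilyloxyphenyl)-2,3-dihydrobenzofuran-5-carbaldehyde
Conditions: MnO2 (activated, excess), CH2Cl2, rt
Reagents that add atoms: none
Why: MnO2 oxidises benzylic alcohols selectively and stops at the aldehyde. Nothing else in 17 is activated now that the ring C phenol is capped.

Step 15
Reactants: 18 (2S,3R)-3-(tert-butyldimethylsilyloxymethyl)-7-methoxy-2-(3-methoxy-4-triisopropylsilyloxyphenyl)-2,3-dihydrobenzofuran-5-carbaldehyde; 19 methyl bis(2,2,2-trifluoroethyl)phosphonoacetate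
Product: 20 methyl (Z)-3-[(2S,3R)-3-(tert-butyldimethylsilyloxymethyl)-7-methoxy-2-(3-methoxy-4-triisopropylsilyloxyphenyl)-2,3-dihydrobenzofuran-5-yl]prop-2-enoate
Conditions: KN(SiMe3)2, 18-crown-6, THF, −78 °C
Reagents that add atoms: none
Why: Still–Gennari variant of the Horner–Wadsworth–Emmons reaction. With the electron-poor trifluoroethyl phosphonate and a dissociated potassium counter-ion, elimination from the kinetic adduct is faster than its reversal, which gives the Z enoate, dependably so with aromatic aldehydes.

Step 16
Reactants: 20 methyl (Z)-3-[(2S,3R)-3-(tert-butyldimethylsilyloxymethyl)-7-methoxy-2-(3-methoxy-4-triisopropylsilyloxyphenyl)-2,3-dihydrobenzofuran-5-yl]prop-2-enoate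
Product: 21 methyl (Z)-3-[(2S,3R)-3-(hydroxymethyl)-7-methoxy-2-(3-methoxy-4-triisopropylsilyloxyphenyl)-2,3-dihydrobenzofuran-5-yl]prop-2-enoate
Conditions: CSA (10 mol%), MeOH/CH2Cl2 1:1, 0 °C
Reagents that add atoms: none
Why: Acid-catalysed methanolysis cleaves the more basic, less hindered alkyl O–TBS bond far faster than the aryl O–TIPS bond. The Z enoate is inert to catalytic acid and ester exchange with methanol is degenerate, which is why C9 is unmasked before the acid-sensitive cinnamyl alcohol exists.

Step 17
Reactants: 21 methyl (Z)-3-[(2S,3R)-3-(hydroxymethyl)-7-methoxy-2-(3-methoxy-4-triisopropylsilyloxyphenyl)-2,3-dihydrobenzofuran-5-yl]prop-2-enoate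
Product: 22 (Z)-3-[(2S,3R)-3-(hydroxymethyl)-7-methoxy-2-(3-methoxy-4-triisopropylsilyloxyphenyl)-2,3-dihydrobenzofuran-5-yl]prop-2-en-1-ol
Conditions: i-Bu2AlH (4 equiv), CH2Cl2, −78 °C; aq. potassium sodium tartrate
Reagents that add atoms: none
Why: Excess i-Bu2AlH reduces the enoate in 1,2-fashion to the allylic alcohol with retention of the Z geometry, and the free hydroxyl only consumes one equivalent. The neutral tartrate work-up avoids ionising the electron-rich cinnamyl alcohol.

Step 18
Reactants: 22 (Z)-3-[(2S,3R)-3-(hydroxymethyl)-7-methoxy-2-(3-methoxy-4-triisopropylsilyloxyphenyl)-2,3-dihydrobenzofuran-5-yl]prop-2-en-1-ol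
Product: 23 (Z)-3-[(2S,3R)-3-(hydroxymethyl)-7-methoxy-2-(3-methoxy-4-triisopropylsilyloxyphenyl)-2,3-dihydrobenzofuran-5-yl]prop-2-enal
Conditions: MnO2 (activated, excess), CH2Cl2, 0 °C to rt, dark
Reagents that add atoms: none
Why: MnO2 oxidises only π-activated alcohols, so the saturated C9 hydroxyl is left and the two primary alcohols are told apart without protecting groups. The neutral heterogeneous medium, short contact and exclusion of light are chosen to keep the Z geometry.

Step 19
Reactants: 24 4-hydroxybenzoic acid
Product: 26 4-(tert-butyldimethylsilyloxy)benzoic acid, via bis-silylated ester 25 (not isolated)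
Conditions: TBSCl (2.5 equiv), imidazole, DMF, rt; then AcOH/THF/H2O, rt
Reagents that add atoms: tert-butyldimethylsilyl chloride, CC(C)(C)[Si](C)(C)Cl
Why: Exhaustive silylation followed by selective hydrolysis. The silyl ester is far more labile to aqueous acid than the aryl silyl ether.

Step 20
Reactants: 23 (Z)-3-[(2S,3R)-3-(hydroxymethyl)-7-methoxy-2-(3-methoxy-4-triisopropylsilyloxyphenyl)-2,3-dihydrobenzofuran-5-yl]prop-2-enal; 26 4-(tert-butyldimethylsilyloxy)benzoic acid
Product: 28 {(2S,3R)-7-methoxy-2-(3-methoxy-4-triisopropylsilyloxyphenyl)-5-[(Z)-3-oxoprop-1-enyl]-2,3-dihydrobenzofuran-3-yl}methyl 4-(tert-butyldimethylsilyloxy)benzoate, via acid chloride 27 (not isolated)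
Conditions: 26, 1-chloro-N,N,2-trimethylprop-1-en-1-amine, CH2Cl2, 0 °C to rt; then 23, pyridine, CH2Cl2, 0 °C, dark
Reagents that add atoms: 1-chloro-N,N,2-trimethylprop-1-en-1-amine, CC(C)=C(Cl)N(C)C (supplies the chlorine of 27 only)
Why: The α-chloroenamine makes the acid chloride under neutral conditions that spare the aryl silyl ether, and O-acylation of the primary alcohol leaves the C9–O bond and both stereocentres untouched. Pyridine is used in place of a 4-aminopyridine catalyst because strongly nucleophilic amines add reversibly to the enal and would isomerise it.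

Step 21
Reactants: 28 {(2S,3R)-7-methoxy-2-(3-methoxy-4-triisopropylsilyloxyphenyl)-5-[(Z)-3-oxoprop-1-enyl]-2,3-dihydrobenzofuran-3-yl}methyl 4-(tert-butyldimethylsilyloxy)benzoate
Product: 29 [(2S,3R)-2-(4-hydroxy-3-methoxyphenyl)-7-methoxy-5-[(Z)-3-oxoprop-1-enyl]-2,3-dihydrobenzofuran-3-yl]methyl 4-hydroxybenzoate (CNP0400980.1)
Conditions: Bu4NF/AcOH 1:1 (2.5 equiv), THF, 0 °C, dark
Reagents that add atoms: none
Why: Fluoride cleaves aryl silyl ethers quickly because phenoxides are good leaving groups from silicon. Acetic acid protonates each phenoxide as it forms, which prevents retro-1,6-opening of O1–C2, ester migration and base-induced isomerisation of the enal.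

## Compound list

1 | methyl vanillate (methyl 4-hydroxy-3-methoxybenzoate) | COC(=O)c1ccc(O)c(OC)c1 | starting material
2 | allyl bromide | C=CCBr | starting material
3 | methyl 4-(allyloxy)-3-methoxybenzoate | C=CCOc1ccc(C(=O)OC)cc1OC | intermediate
4 | methyl 3-allyl-4-hydroxy-5-methoxybenzoate | C=CCc1cc(C(=O)OC)cc(OC)c1O | intermediate
5 | methyl 3-allyl-4-(benzyloxy)-5-methoxybenzoate | C=CCc1cc(C(=O)OC)cc(OC)c1OCc1ccccc1 | intermediate
6 | methyl 4-(benzyloxy)-3-methoxy-5-(2-oxoethyl)benzoate | O=CCc1cc(C(=O)OC)cc(OC)c1OCc1ccccc1 | intermediate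
7 | 2-[2-(benzyloxy)-3-methoxy-5-(methoxycarbonyl)phenyl]acetic acid | O=C(O)Cc1cc(C(=O)OC)cc(OC)c1OCc1ccccc1 | intermediate
8 | 4-(benzyloxy)-3-methoxybenzaldehyde (O-benzylvanillin) | COc1cc(C=O)ccc1OCc1ccccc1 | starting material
9 | (E)-3-[4-(benzyloxy)-3-methoxyphenyl]-2-[2-(benzyloxy)-3-methoxy-5-(methoxycarbonyl)phenyl]prop-2-enoic acid | COc1cc(/C=C(/C(=O)O)c2cc(C(=O)OC)cc(OC)c2OCc2ccccc2)ccc1OCc1ccccc1 | intermediate
10 | (R)-3-[4-(benzyloxy)-3-methoxyphenyl]-2-[2-(benzyloxy)-3-methoxy-5-(methoxycarbonyl)phenyl]propanoic acid | COc1cc(C[C@@H](C(=O)O)c2cc(C(=O)OC)cc(OC)c2OCc2ccccc2)ccc1OCc1ccccc1 | intermediate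
11 | methyl (R)-4-(benzyloxy)-3-{1-[4-(benzyloxy)-3-methoxyphenyl]-3-hydroxypropan-2-yl}-5-methoxybenzoate | COc1cc(C[C@@H](CO)c2cc(C(=O)OC)cc(OC)c2OCc2ccccc2)ccc1OCc1ccccc1 | intermediate
12 | methyl (R)-4-(benzyloxy)-3-{1-[4-(benzyloxy)-3-methoxyphenyl]-3-(tert-butyldimethylsilyloxy)propan-2-yl}-5-methoxybenzoate | COc1cc(C[C@@H](CO[Si](C)(C)C(C)(C)C)c2cc(C(=O)OC)cc(OC)c2OCc2ccccc2)ccc1OCc1ccccc1 | intermediate
13 | methyl (R)-3-[1-(tert-butyldimethylsilyloxy)-3-(4-hydroxy-3-methoxyphenyl)propan-2-yl]-4-hydroxy-5-methoxybenzoate | COc1cc(C[C@@H](CO[Si](C)(C)C(C)(C)C)c2cc(C(=O)OC)cc(OC)c2O)ccc1O | intermediate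
14 | para-quinone methide of 13: methyl (R)-3-[1-(tert-butyldimethylsilyloxy)-3-(3-methoxy-4-oxocyclohexa-2,5-dien-1-ylidene)propan-2-yl]-4-hydroxy-5-methoxybenzoate | COC1=CC(=C[C@@H](CO[Si](C)(C)C(C)(C)C)c2cc(C(=O)OC)cc(OC)c2O)C=CC1=O | intermediate
15 | methyl (2S,3R)-3-(tert-butyldimethylsilyloxymethyl)-2-(4-hydroxy-3-methoxyphenyl)-7-methoxy-2,3-dihydrobenzofuran-5-carboxylate (trans) | COc1cc([C@H]2Oc3c(OC)cc(C(=O)OC)cc3[C@@H]2CO[Si](C)(C)C(C)(C)C)ccc1O | intermediate
16 | methyl (2S,3R)-3-(tert-butyldimethylsilyloxymethyl)-7-methoxy-2-(3-methoxy-4-triisopropylsilyloxyphenyl)-2,3-dihydrobenzofuran-5-carboxylate | COc1cc([C@H]2Oc3c(OC)cc(C(=O)OC)cc3[C@@H]2CO[Si](C)(C)C(C)(C)C)ccc1O[Si](C(C)C)(C(C)C)C(C)C | intermediate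
17 | [(2S,3R)-3-(tert-butyldimethylsilyloxymethyl)-7-methoxy-2-(3-methoxy-4-triisopropylsilyloxyphenyl)-2,3-dihydrobenzofuran-5-yl]methanol | COc1cc([C@H]2Oc3c(OC)cc(CO)cc3[C@@H]2CO[Si](C)(C)C(C)(C)C)ccc1O[Si](C(C)C)(C(C)C)C(C)C | intermediate
18 | (2S,3R)-3-(tert-butyldimethylsilyloxymethyl)-7-methoxy-2-(3-methoxy-4-triisopropylsilyloxyphenyl)-2,3-dihydrobenzofuran-5-carbaldehyde | COc1cc([C@H]2Oc3c(OC)cc(C=O)cc3[C@@H]2CO[Si](C)(C)C(C)(C)C)ccc1O[Si](C(C)C)(C(C)C)C(C)C | intermediate
19 | methyl bis(2,2,2-trifluoroethyl)phosphonoacetate | COC(=O)CP(=O)(OCC(F)(F)F)OCC(F)(F)F | starting material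
20 | methyl (Z)-3-[(2S,3R)-3-(tert-butyldimethylsilyloxymethyl)-7-methoxy-2-(3-methoxy-4-triisopropylsilyloxyphenyl)-2,3-dihydrobenzofuran-5-yl]prop-2-enoate | COc1cc([C@H]2Oc3c(OC)cc(/C=C\C(=O)OC)cc3[C@@H]2CO[Si](C)(C)C(C)(C)C)ccc1O[Si](C(C)C)(C(C)C)C(C)C | intermediate
21 | methyl (Z)-3-[(2S,3R)-3-(hydroxymethyl)-7-methoxy-2-(3-methoxy-4-triisopropylsilyloxyphenyl)-2,3-dihydrobenzofuran-5-yl]prop-2-enoate | COc1cc([C@H]2Oc3c(OC)cc(/C=C\C(=O)OC)cc3[C@@H]2CO)ccc1O[Si](C(C)C)(C(C)C)C(C)C | intermediate
22 | (Z)-3-[(2S,3R)-3-(hydroxymethyl)-7-methoxy-2-(3-methoxy-4-triisopropylsilyloxyphenyl)-2,3-dihydrobenzofuran-5-yl]prop-2-en-1-ol | COc1cc([C@H]2Oc3c(OC)cc(/C=C\CO)cc3[C@@H]2CO)ccc1O[Si](C(C)C)(C(C)C)C(C)C | intermediate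
23 | (Z)-3-[(2S,3R)-3-(hydroxymethyl)-7-methoxy-2-(3-methoxy-4-triisopropylsilyloxyphenyl)-2,3-dihydrobenzofuran-5-yl]prop-2-enal | COc1cc([C@H]2Oc3c(OC)cc(/C=C\C=O)cc3[C@@H]2CO)ccc1O[Si](C(C)C)(C(C)C)C(C)C | intermediate
24 | 4-hydroxybenzoic acid | O=C(O)c1ccc(O)cc1 | starting material
25 | tert-butyldimethylsilyl 4-(tert-butyldimethylsilyloxy)benzoate | CC(C)(C)[Si](C)(C)Oc1ccc(C(=O)O[Si](C)(C)C(C)(C)C)cc1 | intermediate
26 | 4-(tert-butyldimethylsilyloxy)benzoic acid | CC(C)(C)[Si](C)(C)Oc1ccc(C(=O)O)cc1 | intermediate
27 | 4-(tert-butyldimethylsilyloxy)benzoyl chloride | CC(C)(C)[Si](C)(C)Oc1ccc(C(=O)Cl)cc1 | intermediate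
28 | {(2S,3R)-7-methoxy-2-(3-methoxy-4-triisopropylsilyloxyphenyl)-5-[(Z)-3-oxoprop-1-enyl]-2,3-dihydrobenzofuran-3-yl}methyl 4-(tert-butyldimethylsilyloxy)benzoate | COc1cc([C@H]2Oc3c(OC)cc(/C=C\C=O)cc3[C@@H]2COC(=O)c2ccc(O[Si](C)(C)C(C)(C)C)cc2)ccc1O[Si](C(C)C)(C(C)C)C(C)C | intermediate
29 | [(2S,3R)-2-(4-hydroxy-3-methoxyphenyl)-7-methoxy-5-[(Z)-3-oxoprop-1-enyl]-2,3-dihydrobenzofuran-3-yl]methyl 4-hydroxybenzoate (CNP0400980.1) | COc1cc([C@H]2Oc3c(OC)cc(/C=C\C=O)cc3[C@@H]2COC(=O)c2ccc(O)cc2)ccc1O | target

## Step count and least certain steps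

Total step count: 21. Longest linear sequence: 20 steps (steps 1–18, 20 and 21). Step 19 is a one-step side branch.

**Step 11 (key step).**
- **Risk.** The most likely failures are tautomerisation of the quinone methide along C2–C3 before ring closure (loss of the C3 configuration), radical coupling of the ring C phenoxyl at its free ortho position, and further dehydrogenation of ring B by surplus oxidant. All three arise because a guaiacol with only one ortho substituent gives a short-lived, unhindered quinone methide.
- **Fallback.** The same quinone methide would be reached without an oxidant, by dehydration of a C2 carbinol. Setting out from 7, the acid would be coupled (EDC, DMAP) with (S)-4-benzyloxazolidin-2-one to give the (4S)-arylacetyl imide F1. An Evans syn-aldol reaction (Bu2BOTf, i-Pr2NEt, then 8) would give the (2S,3S)-aldol adduct F2, whose α-carbon already has the C3 configuration of 15. LiBH4 would release the (1S,2R)-1,3-diol F3, and TBSCl would silylate its primary hydroxyl selectively to give the mono-TBS ether F4. Hydrogenolysis would then give the bisphenol carbinol F5. Catalytic PPTS in CH2Cl2 would ionise the para-hydroxybenzylic alcohol of F5 to 14, which closes as in the main route, so the fallback comes back at 15.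

**Step 7.**
- **Risk.** Hydrogen delivery may be slow or poorly face-selective, because the ortho benzyloxy group twists the α-aryl ring and crowds the carboxylate-bound metal. Any geometric impurity in 9 would also erode the enantiomeric purity.
- **Fallback.** An auxiliary-controlled alkylation would replace the hydrogenation. Setting out from 7, coupling with (R)-4-benzyloxazolidin-2-one would give the (4R)-arylacetyl imide F6. In parallel, 8 would be reduced (NaBH4) to 4-(benzyloxy)-3-methoxybenzyl alcohol F7 and converted (PBr3) into 4-(benzyloxy)-3-methoxybenzyl bromide F8. Evans alkylation of the chelated Z-enolate of F6 (NaN(SiMe3)2, THF, −78 °C) with F8, anti to the benzyl group of the auxiliary, would give the (2R)-alkylated imide F9. LiBH4 would then deliver 11 directly, so the fallback bypasses steps 6–8 and comes back at 11.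

**Step 18.**
- **Risk.** Partial Z-to-E isomerisation may occur on the oxide surface during long contact, and the two alcohols may be incompletely discriminated if a very active batch of oxidant is used.
- **Fallback.** The alcohols would be told apart by protecting groups, so that a homogeneous buffered oxidant acts on a mono-alcohol and the acylation precedes the enal. Setting out from 20, i-Bu2AlH would give the C9-silylated Z-allylic alcohol F10, and levulinic acid with EDC and DMAP its levulinate F11. PPTS in MeOH would free the C9 alcohol F12. Acid 26 with EDC and DMAP would give the C9 4-(tert-butyldimethylsilyloxy)benzoate F13, and hydrazine acetate would remove the levulinate to give the Z-allylic alcohol F14. Dess–Martin periodinane buffered with NaHCO3 would then give 28, where the fallback comes back.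

**Step 20.**
- **Risk.** The amine base may add reversibly to the enal and cause loss of the Z geometry. Acylation of the β-branched primary alcohol may also be slow enough to prolong that exposure.
- **Fallback.** The C9–O bond would be formed by alcohol activation rather than by acyl transfer. Setting out from 23 and 26, a Mitsunobu esterification with the betaine pre-formed from PPh3 and DIAD (THF, 0 °C, dark) leaves no free amine or phosphine in solution and comes back at 28. It makes no new compound.

**Step 21.**
- **Risk.** Isomerisation of the enal, or opening of O1–C2, may be triggered by transient phenoxide or by basic fluoride if the buffering is insufficient.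
- **Fallback.** The silyl groups would be removed before the enal exists. Setting out from 20 and following the detour described for step 18 as far as the Z-allylic alcohol F14, Bu4NF/AcOH would give the fully desilylated Z-allylic alcohol F15. One equivalent of DDQ in THF at 0 °C dehydrogenates para-alkoxycinnamyl alcohols by hydride abstraction faster than it attacks the ring C guaiacol. It would form the enal as the very last operation and come back at 29.

## Further compounds

F1 | step 11 | methyl 4-(benzyloxy)-3-{2-[(4S)-4-benzyl-2-oxo-1,3-oxazolidin-3-yl]-2-oxoethyl}-5-methoxybenzoate | COC(=O)c1cc(OC)c(OCc2ccccc2)c(CC(=O)N2[C@@H](Cc3ccccc3)COC2=O)c1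
F2 | step 11 | (4S)-4-benzyl-3-{(2S,3S)-3-[4-(benzyloxy)-3-methoxyphenyl]-2-[2-(benzyloxy)-3-methoxy-5-(methoxycarbonyl)phenyl]-3-hydroxypropanoyl}-1,3-oxazolidin-2-one | COc1cc([C@@H](O)[C@@H](C(=O)N2[C@@H](Cc3ccccc3)COC2=O)c2cc(C(=O)OC)cc(OC)c2OCc2ccccc2)ccc1OCc1ccccc1
F3 | step 11 | methyl 4-(benzyloxy)-3-{(1S,2R)-1-[4-(benzyloxy)-3-methoxyphenyl]-1,3-dihydroxypropan-2-yl}-5-methoxybenzoate | COc1cc([C@@H](O)[C@@H](CO)c2cc(C(=O)OC)cc(OC)c2OCc2ccccc2)ccc1OCc1ccccc1
F4 | step 11 | methyl 4-(benzyloxy)-3-{(1S,2R)-1-[4-(benzyloxy)-3-methoxyphenyl]-3-(tert-butyldimethylsilyloxy)-1-hydroxypropan-2-yl}-5-methoxybenzoate | COc1cc([C@@H](O)[C@@H](CO[Si](C)(C)C(C)(C)C)c2cc(C(=O)OC)cc(OC)c2OCc2ccccc2)ccc1OCc1ccccc1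
F5 | step 11 | methyl 3-[(1S,2R)-3-(tert-butyldimethylsilyloxy)-1-hydroxy-1-(4-hydroxy-3-methoxyphenyl)propan-2-yl]-4-hydroxy-5-methoxybenzoate | COc1cc([C@@H](O)[C@@H](CO[Si](C)(C)C(C)(C)C)c2cc(C(=O)OC)cc(OC)c2O)ccc1O
F6 | step 7 | methyl 4-(benzyloxy)-3-{2-[(4R)-4-benzyl-2-oxo-1,3-oxazolidin-3-yl]-2-oxoethyl}-5-methoxybenzoate | COC(=O)c1cc(OC)c(OCc2ccccc2)c(CC(=O)N2[C@H](Cc3ccccc3)COC2=O)c1
F7 | step 7 | 4-(benzyloxy)-3-methoxybenzyl alcohol | COc1cc(CO)ccc1OCc1ccccc1
F8 | step 7 | 4-(benzyloxy)-3-methoxybenzyl bromide | COc1cc(CBr)ccc1OCc1ccccc1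
F9 | step 7 | (4R)-4-benzyl-3-{(2R)-3-[4-(benzyloxy)-3-methoxyphenyl]-2-[2-(benzyloxy)-3-methoxy-5-(methoxycarbonyl)phenyl]propanoyl}-1,3-oxazolidin-2-one | COc1cc(C[C@@H](C(=O)N2[C@H](Cc3ccccc3)COC2=O)c2cc(C(=O)OC)cc(OC)c2OCc2ccccc2)ccc1OCc1ccccc1
F10 | step 18 | (Z)-3-[(2S,3R)-3-(tert-butyldimethylsilyloxymethyl)-7-methoxy-2-(3-methoxy-4-triisopropylsilyloxyphenyl)-2,3-dihydrobenzofuran-5-yl]prop-2-en-1-ol | COc1cc([C@H]2Oc3c(OC)cc(/C=C\CO)cc3[C@@H]2CO[Si](C)(C)C(C)(C)C)ccc1O[Si](C(C)C)(C(C)C)C(C)C
F11 | step 18 | (Z)-3-[(2S,3R)-3-(tert-butyldimethylsilyloxymethyl)-7-methoxy-2-(3-methoxy-4-triisopropylsilyloxyphenyl)-2,3-dihydrobenzofuran-5-yl]prop-2-enyl 4-oxopentanoate | COc1cc([C@H]2Oc3c(OC)cc(/C=C\COC(=O)CCC(C)=O)cc3[C@@H]2CO[Si](C)(C)C(C)(C)C)ccc1O[Si](C(C)C)(C(C)C)C(C)C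
F12 | step 18 | (Z)-3-[(2S,3R)-3-(hydroxymethyl)-7-methoxy-2-(3-methoxy-4-triisopropylsilyloxyphenyl)-2,3-dihydrobenzofuran-5-yl]prop-2-enyl 4-oxopentanoate | COc1cc([C@H]2Oc3c(OC)cc(/C=C\COC(=O)CCC(C)=O)cc3[C@@H]2CO)ccc1O[Si](C(C)C)(C(C)C)C(C)C
F13 | step 18 | {(2S,3R)-7-methoxy-2-(3-methoxy-4-triisopropylsilyloxyphenyl)-5-[(Z)-3-(4-oxopentanoyloxy)prop-1-enyl]-2,3-dihydrobenzofuran-3-yl}methyl 4-(tert-butyldimethylsilyloxy)benzoate | COc1cc([C@H]2Oc3c(OC)cc(/C=C\COC(=O)CCC(C)=O)cc3[C@@H]2COC(=O)c2ccc(O[Si](C)(C)C(C)(C)C)cc2)ccc1O[Si](C(C)C)(C(C)C)C(C)C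
F14 | step 18 | {(2S,3R)-5-[(Z)-3-hydroxyprop-1-enyl]-7-methoxy-2-(3-methoxy-4-triisopropylsilyloxyphenyl)-2,3-dihydrobenzofuran-3-yl}methyl 4-(tert-butyldimethylsilyloxy)benzoate | COc1cc([C@H]2Oc3c(OC)cc(/C=C\CO)cc3[C@@H]2COC(=O)c2ccc(O[Si](C)(C)C(C)(C)C)cc2)ccc1O[Si](C(C)C)(C(C)C)C(C)C
F0 | step 20 | none | none
F15 | step 21 | [(2S,3R)-2-(4-hydroxy-3-methoxyphenyl)-5-[(Z)-3-hydroxyprop-1-enyl]-7-methoxy-2,3-dihydrobenzofuran-3-yl]methyl 4-hydroxybenzoate | COc1cc([C@H]2Oc3c(OC)cc(/C=C\CO)cc3[C@@H]2COC(=O)c2ccc(O)cc2)ccc1O
A1 | alternative 1 | 5-(dimethoxymethyl)-7-methoxybenzofuran | COC(OC)c1cc(OC)c2occc2c1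
A2 | alternative 1 | 2-(3-methoxy-4-triisopropylsilyloxyphenyl)-4,4,5,5-tetramethyl-1,3,2-dioxaborolane | COc1cc(B2OC(C)(C)C(C)(C)O2)ccc1O[Si](C(C)C)(C(C)C)C(C)C
A3 | alternative 1 | 3-allyl-5-(dimethoxymethyl)-7-methoxy-2-(3-methoxy-4-triisopropylsilyloxyphenyl)-2-(pinacolboryl)-2,3-dihydrobenzofuran (aryl and allyl trans) | COc1cc([C@@]2(B4OC(C)(C)C(C)(C)O4)Oc3c(OC)cc(C(OC)OC)cc3[C@@H]2CC=C)ccc1O[Si](C(C)C)(C(C)C)C(C)C
A4 | alternative 2 | (2S)-6-bromo-8-methoxy-2-(3-methoxy-4-pivaloyloxyphenyl)chroman-4-one | COc1cc([C@@H]2CC(=O)c3cc(Br)cc(OC)c3O2)ccc1OC(=O)C(C)(C)C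
A5 | alternative 2 | methyl trans-(2S,3S)-5-bromo-7-methoxy-2-(3-methoxy-4-pivaloyloxyphenyl)-2,3-dihydrobenzofuran-3-carboxylate | COc1cc([C@H]2Oc3c(OC)cc(Br)cc3[C@@H]2C(=O)OC)ccc1OC(=O)C(C)(C)C
A6 | alternative 3 | (E)-4-bromo-2-methoxy-6-(2-nitrovinyl)phenol | COc1cc(Br)cc(/C=C/[N+](=O)[O-])c1O
A7 | alternative 3 | trans-1-[3-methoxy-4-(triisopropylsilyloxy)benzyl]-2,5-dimethylthiolan-1-ium tetrafluoroborate (one enantiomer, thiolane stereochemistry not shown) | COc1cc(C[S+]2C(C)CCC2C)ccc1O[Si](C(C)C)(C(C)C)C(C)C.F[B-](F)(F)F
A8 | alternative 3 | trans-(2S,3R)-5-bromo-7-methoxy-2-(3-methoxy-4-triisopropylsilyloxyphenyl)-3-(nitromethyl)-2,3-dihydrobenzofuran | COc1cc([C@H]2Oc3c(OC)cc(Br)cc3[C@@H]2C[N+](=O)[O-])ccc1O[Si](C(C)C)(C(C)C)C(C)C
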